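## Structural features

The target is a single tetrahydropyran (numbered here O1, C2 to C6) with a 4-hydroxy-3-methoxyphenyl group (ring A) directly on C2, a free secondary hydroxyl on C4, and on C6 a two-carbon chain (C7, C8) ending in a second 4-hydroxy-3-methoxyphenyl group (ring B). The three stereocentres C2, C4 and C6 (all S) are separated by the methylene carbons C3 and C5, so each pair stands in a 1,3-relationship. The C2 aryl group and the C6 chain are cis and both equatorial in the chair, and the C4 hydroxyl is trans to both and therefore axial. The fragile point is the C2–O1 bond, a benzylic ether para to an oxygen substituent, which acid can ionise toward a quinone-methide-like cation and which hydrogenolysis can cut. The two phenols are acidic and easily oxidised and have to be masked through every basic, organometallic and electrophilic operation. The real difficulty is the 1,3,5-array around the ring oxygen with an axial alcohol (the less stable C4 epimer), together with a benzylic C2 centre that must be set without passing through an open cation. The key step exploits the fact that removing the C4 hydroxyl leaves a C3=C4 double bond inside the ring, flanked by the two oxygen-bearing carbons C2 and C6: such a cyclic allyl homoallyl ether is the metathesis product of a vinyl group on C2 and an allyl group on C6. Because C2 and C6 both hang on O1, both can be fixed on an open-chain ether before the ring exists, and the C3=C4 alkene then serves as a masked C4 carbinol whose polarity is biased by the allylic C2–O1 bond.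

## Logic of the disconnections

**16 to 15.** The two phenolic O–CH2Ph bonds are cut. Free phenols would quench the organolithium, the cuprous alkoxide and the aluminium hydride used earlier and would invite arene mercuration. Benzyl ethers arise in the same operation that esterifies each acid and survive every later step. The skeleton is unchanged; the gain is one uniform, tolerant protecting group. The forward step must remove two aryl benzyl ethers and leave the benzylic C2–O1 bond of the ring.

**15 to 13.** The C4–O bond and one C3–H bond are cut (hydration transform). The axial C4 hydroxyl is the less stable epimer. As the anti adduct of water to a ring alkene it becomes a question of regio- and facial selectivity that the ring itself answers. One stereocentre disappears and the retron for ring-closing metathesis appears. The forward step must place oxygen on C4 and not on C3, deliver it axially, and spare the electron-rich arenes.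

**13 to 12 (strategic cut).** The C3=C4 double bond is cut. It lies between two carbons that each connect to O1 through a stereocentre, and its formation from two terminal alkenes is one of the most dependable ring closures. The ring disappears and an acyclic ether remains whose two stereocentres (1S on the arylallyl carbon, 3S on the hexenyl carbon, which map onto 2S and 6S) can be made separately. The forward step must close the ring without double-bond migration and without disturbing the doubly activated C2 position.

**12 to 5 and 9.** The O1–C2 bond is cut. This divides the molecule into two halves of similar size, each with one arene. A branched allylic ether is the retron of iridium-catalysed allylic substitution, which creates C2 from an achiral linear carbonate under ligand control. The gain is convergence and the removal of the benzylic stereocentre from both fragment syntheses. The forward step must favour the branched over the linear ether, must let the ligand and not the C6 centre decide C2, and needs a soft (cuprous) alkoxide.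

**5 to 3 and 4.** The C5–C6 bond is cut (carbonyl allylation transform). Enantioselective allyl transfer to an aldehyde brings in C4 and C5 with the alkene needed later and creates C6 in the same step. The fragment falls to an achiral aldehyde and a commercial allyl donor. The forward step must distinguish the faces of an unbranched, unhindered aldehyde.

**3 to 2 to 1.** The aldehyde of 3 is traced to the ester C–O bond of 2, and the two O–benzyl bonds of 2 to benzyl bromide and 1. One alkylation masks the phenol and turns the acid into a reducible ester. The demand is that hydride addition stops at the aldehyde.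

**9 to 8 to 7 to 6.** The carbonate C–O bond of 9 is cut to 8, the carbinol of 8 is traced to the ester of 7, and the O–benzyl bonds of 7 to 6. A tert-butyl carbonate is chosen instead of a methyl carbonate because methoxide released on ionisation would compete as a nucleophile, whereas tert-butoxide is too hindered. The E double bond of 6 is carried through unchanged, so the demand is 1,2-reduction without conjugate reduction.

## Other disconnections considered

**Alternative 1:** The cut is the C2–C3 bond of the ketone (2S,6S)-2-(4-benzyloxy-3-methoxyphenyl)-6-[2-(4-benzyloxy-3-methoxyphenyl)ethyl]tetrahydro-4H-pyran-4-one A1.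
- *Forward step:* the cis-dioxanone A3 would be methylenated with Cp2Ti(CH3)2 to the enol acetal A2. Me2AlCl would ionise A2 to an aryl-stabilised oxocarbenium and an aluminium enolate, which recombine through carbon to A1. Hydride delivery from the equatorial side with LiBH(s-Bu)3 and debenzylation would finish.
- *In favour:* ring, C2–C3 bond and the C2 centre are formed together, with the cis outcome expected from a chair-like ion pair. Ring A assists ionisation. The C4 ketone lets a bulky hydride set the axial alcohol by reagent control; on control of C4 this is better than the chosen plan, whose hydration depends on both regio- and facial selectivity.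
- *Against:* the same electron-rich oxocarbenium is long-lived and could lose its partner, epimerise, or be trapped by an arene. Acetal formation with a deactivated aromatic aldehyde is slow. A3 requires the C6 carbinol to be set beforehand, and titanium and aluminium reagents are used in stoichiometric amounts.
- *Comparison:* on structure the two plans are equally convergent, and this key step builds more (one C–C bond, one ring, one stereocentre against one C=C bond, one ring, none). On mechanism it is ionic at exactly the benzylic centre that the chosen plan keeps covalently intact once the catalyst has set it. On step economy it is about equal or one to two steps longer.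

**Alternative 2:** The cut is the O1–C2 bond.
- *Forward step:* the syn-diol A5 (ring A free, ring B as pivalate) would be oxidised by two electrons with 2,3-dichloro-5,6-dicyano-1,4-benzoquinone or at a carbon anode to a para-quinone methide at C2. The C6 hydroxyl would add to give the ring B pivalate of 16, A4, and ester cleavage would end the route.
- *In favour:* fewest protecting groups. The fragile benzylic ether is made last, under conditions where reversible addition can correct C2 toward the cis isomer. No hydrogenolysis is run next to that ether, which is better than the chosen plan on this point. The step count should be equal or lower.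
- *Against:* A4 has a more oxidisable benzylic C–H than A5, so over-oxidation is built in. Selection between two guaiacyl rings rests on a single pivalate. A5 is nearly meso, its two ends differing only by acylation, so any acyl transfer between the phenols would erase the enantiomeric purity. The syn-diol still has to be made stereoselectively.
- *Comparison:* on structure it forms only a C–O bond and sets C2, with C4 and C6 made earlier. On mechanism it is oxidative and cationic against a neutral metal carbene, and so less predictable. On step economy it is equal or better.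

**Alternative 3:** The cut is the C5–C6 bond.
- *Forward step:* the iodide A7 would give a C5 radical with Bu3SnH and azobisisobutyronitrile, which adds 6-exo to the β-carbon of the alkoxyacrylate to give the cis ester A6.
- *In favour:* C2 and C4 are fixed in the open chain by well-tested methods, so no late hydration is needed; on security of C4 this is better than the chosen plan. The cyclisation is neutral and tolerant, and equal to metathesis in functional-group compatibility.
- *Against:* A6 carries C7 and C8 only as an acetate arm, so ring B must be attached afterwards by reduction, aryl addition and removal of the benzylic oxygen. The silyloxy group has to sit axial in the cyclisation chair, which may erode the cis preference. Tin hydride is stoichiometric, and A7 needs two stereocentres and a primary iodide.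
- *Comparison:* on structure it builds a ring C–C bond and sets C6 but is linear, not convergent. On mechanism it is a radical chain with comparable tolerance. On step economy it is clearly longer, by three or four steps after the key step alone.

Key step: step 8

Assumption: the sense of induction assigned to (R)-BINOL in step 3 and to the (Sa,S,S) phosphoramidite in step 7 follows the usual correlations for unbranched aldehydes and cinnamyl-type carbonates; should a first run show the opposite sense, the antipodal ligand would be used without other change.

## Route

Step 1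
Reactants: 1 3-(4-hydroxy-3-methoxyphenyl)propanoic acid
Product: 2 benzyl 3-(4-benzyloxy-3-methoxyphenyl)propanoate
Conditions: BnBr (2.4 equiv), K2CO3 (3 equiv), DMF, 60 °C
Reagents that add atoms: benzyl bromide, BrCc1ccccc1
Why: Williamson etherification of the phenoxide and SN2 alkylation of the carboxylate occur together, so one operation masks the phenol and turns the acid into a reducible ester; no stereocentre is involved.

Step 2
Reactants: 2 benzyl 3-(4-benzyloxy-3-methoxyphenyl)propanoate
Product: 3 3-(4-benzyloxy-3-methoxyphenyl)propanal
Conditions: i-Bu2AlH (1.1 equiv), CH2Cl2, −78 °C; aq KNaC4H4O6 work-up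
Reagents that add atoms: none
Why: Partial reduction of an ester: one equivalent of i-Bu2AlH at −78 °C transfers a single hydride and the aldehyde is released only on cold aqueous quench; the aryl benzyl ether is inert to the hydride.

Step 3
Reactants: 3 3-(4-benzyloxy-3-methoxyphenyl)propanal; 4 allyltributylstannane
Product: 5 (S)-1-(4-benzyloxy-3-methoxyphenyl)hex-5-en-3-ol
Conditions: (R)-BINOL (10 mol %), Ti(OiPr)4 (10 mol %), 4 Å MS, CH2Cl2, −20 °C
Reagents that add atoms: none
Why: Keck asymmetric allylation: the chiral titanium–BINOL Lewis acid binds the aldehyde and the allylstannane adds through an open transition state to one carbonyl face; with (R)-BINOL an unbranched aldehyde is expected to give the S alcohol (allyl outranks the arylethyl chain), which sets C6.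

Step 4
Reactants: 6 ferulic acid
Product: 7 benzyl (E)-3-(4-benzyloxy-3-methoxyphenyl)prop-2-enoate
Conditions: BnBr (2.4 equiv), K2CO3 (3 equiv), DMF, 60 °C
Reagents that add atoms: benzyl bromide, BrCc1ccccc1
Why: The same double O-alkylation as in step 1 (Williamson ether synthesis and carboxylate alkylation); the E double bond is not touched.

Step 5
Reactants: 7 benzyl (E)-3-(4-benzyloxy-3-methoxyphenyl)prop-2-enoate
Product: 8 (E)-3-(4-benzyloxy-3-methoxyphenyl)prop-2-en-1-ol
Conditions: i-Bu2AlH (2.5 equiv), CH2Cl2, −78 → 0 °C
Reagents that add atoms: none
Why: i-Bu2AlH reduces α,β-unsaturated esters by 1,2-addition to the allylic alcohol without conjugate reduction, so the E geometry is kept; the benzyl alcohol released from the ester is removed by chromatography.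

Step 6
Reactants: 8 (E)-3-(4-benzyloxy-3-methoxyphenyl)prop-2-en-1-ol
Product: 9 tert-butyl (E)-3-(4-benzyloxy-3-methoxyphenyl)prop-2-en-1-yl carbonate
Conditions: Boc2O (1.3 equiv), Bu4NHSO4 (5 mol %), 30% aq NaOH, CH2Cl2, 0 °C → rt
Reagents that add atoms: di-tert-butyl dicarbonate, CC(C)(C)OC(=O)OC(=O)OC(C)(C)C
Why: O-acylation of a primary allylic alcohol under phase-transfer catalysis; the tert-butyl carbonate is preferred to a methyl carbonate because the tert-butoxide set free on ionisation in step 7 is too hindered to compete with the alkoxide of 5 for the allyl complex.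

Step 7
Reactants: 5 (S)-1-(4-benzyloxy-3-methoxyphenyl)hex-5-en-3-ol; 9 tert-butyl (E)-3-(4-benzyloxy-3-methoxyphenyl)prop-2-en-1-yl carbonate
Product: 12 (3S)-1-(4-benzyloxy-3-methoxyphenyl)hex-5-en-3-yl (1S)-1-(4-benzyloxy-3-methoxyphenyl)prop-2-en-1-yl ether, via lithium alkoxide 10 (not isolated), via cuprous alkoxide 11 (not isolated)
Conditions: 5, n-BuLi (1.0 equiv), THF, 0 °C; CuI (1.0 equiv), rt; then 9, [Ir(cod)Cl]2 (2 mol %), (Sa,S,S)-L (4 mol %), THF, rt [L = O,O′-(1,1′-binaphthalene-2,2′-diyl) N,N-bis(1-phenylethyl)phosphoramidite]
Reagents that add atoms: n-butyllithium, [Li]CCCC (supplies the lithium of 10); CuI, [Cu]I (supplies the copper of 11)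
Why: Iridium-catalysed asymmetric allylic etherification: 9 adds oxidatively to the cyclometalated iridium phosphoramidite complex to give an allyl complex of trivalent iridium, which the soft cuprous alkoxide 11 attacks at the aryl-substituted terminus to give the branched ether. The new C2 centre is set by the ligand (catalyst control; the (Sa,S,S) antipode is the one expected to give 1S with cinnamyl-type carbonates), and the remote C6 centre of 5 should not override it. Benzyl ethers and both terminal alkenes are inert.

Step 8
Reactants: 12 (3S)-1-(4-benzyloxy-3-methoxyphenyl)hex-5-en-3-yl (1S)-1-(4-benzyloxy-3-methoxyphenyl)prop-2-en-1-yl ether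
Product: 13 (2S,6S)-2-(4-benzyloxy-3-methoxyphenyl)-6-[2-(4-benzyloxy-3-methoxyphenyl)ethyl]-5,6-dihydro-2H-pyran
Conditions: second-generation Grubbs catalyst (H2IMes)(PCy3)Cl2Ru=CHPh (5 mol %), 1,4-benzoquinone (10 mol %), CH2Cl2 (0.01 M), 40 °C
Reagents that add atoms: none
Why: Ring-closing olefin metathesis of an allyl homoallyl ether, the standard entry to 5,6-dihydro-2H-pyrans. The ruthenium benzylidene exchanges first with the less hindered allyl terminus on the C6 side to put the metal on C4; intramolecular [2+2] cycloaddition with the C2 vinyl group gives a ruthenacyclobutane, whose cycloreversion releases 13 and a ruthenium methylidene that carries the chain, with ethylene lost to the gas phase. The six-membered ring is closed between C3 and C4 with the alkene endocyclic and necessarily Z, a ring size for which closure is fast and strain-free. No stereocentre is formed: C2 and C6 take part in no bond that is made or broken, so the 2S,6S (cis) relationship of 13 is inherited from 12. The selectivity needed is ring closure over acyclic diene oligomerisation and over double-bond migration by ruthenium hydrides, which would move either terminal alkene into conjugation with oxygen or the arene. High dilution, two monosubstituted alkenes, the favourable ring size and the hydride scavenger 1,4-benzoquinone secure this. Benzyl ethers, aryl methyl ethers and the benzylic ether are inert to the carbene under these neutral conditions.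

Step 9
Reactants: 13 (2S,6S)-2-(4-benzyloxy-3-methoxyphenyl)-6-[2-(4-benzyloxy-3-methoxyphenyl)ethyl]-5,6-dihydro-2H-pyran
Product: 15 (2S,4S,6S)-2-(4-benzyloxy-3-methoxyphenyl)-6-[2-(4-benzyloxy-3-methoxyphenyl)ethyl]tetrahydro-2H-pyran-4-ol, via organomercury acetate 14 (not isolated)
Conditions: Hg(OAc)2 (1.2 equiv), THF–H2O (1:1), 0 °C → rt; then 3 M aq NaOH, NaBH4, 0 °C
Reagents that add atoms: Hg(OAc)2, CC(=O)O[Hg]OC(C)=O (supplies the HgOAc group of 14); water, O (supplies the C4 hydroxyl of 14 and 15)
Why: Oxymercuration–demercuration: divalent mercury forms a mercurinium ion reversibly and water opens it at C4, the carbon farther from the electron-withdrawing allylic C2–O1 bond, in a trans-diaxial manner (Fürst–Plattner rule) on the half-chair that keeps the C2 and C6 substituents equatorial. This places mercury axial on C3 and the hydroxyl axial on C4, trans to both substituents, which is the 4S configuration; NaBH4 then replaces mercury by hydrogen through a radical without touching C4.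

Step 10
Reactants: 15 (2S,4S,6S)-2-(4-benzyloxy-3-methoxyphenyl)-6-[2-(4-benzyloxy-3-methoxyphenyl)ethyl]tetrahydro-2H-pyran-4-ol
Product: 16 (2S,4S,6S)-2-(4-hydroxy-3-methoxyphenyl)-6-[2-(4-hydroxy-3-methoxyphenyl)ethyl]tetrahydro-2H-pyran-4-ol
Conditions: H2 (1 atm), Pd/C (10%), EtOAc, rt
Reagents that add atoms: none
Why: Hydrogenolysis of aryl benzyl ethers over palladium metal is much faster than cleavage of a ring dialkyl benzylic ether, so in a neutral solvent at one atmosphere, with the reaction stopped after uptake of two equivalents of hydrogen, the C2–O1 bond should survive; no stereocentre is touched.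

## Compound list

1 | 3-(4-hydroxy-3-methoxyphenyl)propanoic acid | OC(=O)CCc1ccc(O)c(OC)c1 | starting material
2 | benzyl 3-(4-benzyloxy-3-methoxyphenyl)propanoate | COc1cc(CCC(=O)OCc2ccccc2)ccc1OCc1ccccc1 | intermediate
3 | 3-(4-benzyloxy-3-methoxyphenyl)propanal | COc1cc(CCC=O)ccc1OCc1ccccc1 | intermediate
4 | allyltributylstannane | C=CC[Sn](CCCC)(CCCC)CCCC | starting material
5 | (S)-1-(4-benzyloxy-3-methoxyphenyl)hex-5-en-3-ol | COc1cc(CC[C@H](O)CC=C)ccc1OCc1ccccc1 | intermediate
6 | ferulic acid, (E)-3-(4-hydroxy-3-methoxyphenyl)prop-2-enoic acid | OC(=O)/C=C/c1ccc(O)c(OC)c1 | starting material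
7 | benzyl (E)-3-(4-benzyloxy-3-methoxyphenyl)prop-2-enoate | COc1cc(/C=C/C(=O)OCc2ccccc2)ccc1OCc1ccccc1 | intermediate
8 | (E)-3-(4-benzyloxy-3-methoxyphenyl)prop-2-en-1-ol | COc1cc(/C=C/CO)ccc1OCc1ccccc1 | intermediate
9 | tert-butyl (E)-3-(4-benzyloxy-3-methoxyphenyl)prop-2-en-1-yl carbonate | COc1cc(/C=C/COC(=O)OC(C)(C)C)ccc1OCc1ccccc1 | intermediate
10 | lithium (S)-1-(4-benzyloxy-3-methoxyphenyl)hex-5-en-3-olate (not isolated) | [Li+].COc1cc(CC[C@H]([O-])CC=C)ccc1OCc1ccccc1 | intermediate
11 | copper (S)-1-(4-benzyloxy-3-methoxyphenyl)hex-5-en-3-olate, monovalent copper (not isolated) | COc1cc(CC[C@H](O[Cu])CC=C)ccc1OCc1ccccc1 | intermediate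
12 | (3S)-1-(4-benzyloxy-3-methoxyphenyl)hex-5-en-3-yl (1S)-1-(4-benzyloxy-3-methoxyphenyl)prop-2-en-1-yl ether | COc1cc(CC[C@H](O[C@H](c3ccc(OCc4ccccc4)c(OC)c3)C=C)CC=C)ccc1OCc1ccccc1 | intermediate
13 | (2S,6S)-2-(4-benzyloxy-3-methoxyphenyl)-6-[2-(4-benzyloxy-3-methoxyphenyl)ethyl]-5,6-dihydro-2H-pyran (cis) | COc1cc(CC[C@H]2CC=C[C@@H](c3ccc(OCc4ccccc4)c(OC)c3)O2)ccc1OCc1ccccc1 | intermediate
14 | [(2R,3R,4S,6S)-2-(4-benzyloxy-3-methoxyphenyl)-6-[2-(4-benzyloxy-3-methoxyphenyl)ethyl]-4-hydroxytetrahydro-2H-pyran-3-yl]mercury acetate, HgOAc and OH trans-diaxial (not isolated) | COc1cc(CC[C@H]2C[C@H](O)[C@@H]([Hg]OC(C)=O)[C@@H](c3ccc(OCc4ccccc4)c(OC)c3)O2)ccc1OCc1ccccc1 | intermediate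
15 | (2S,4S,6S)-2-(4-benzyloxy-3-methoxyphenyl)-6-[2-(4-benzyloxy-3-methoxyphenyl)ethyl]tetrahydro-2H-pyran-4-ol | COc1cc(CC[C@H]2C[C@H](O)C[C@@H](c3ccc(OCc4ccccc4)c(OC)c3)O2)ccc1OCc1ccccc1 | intermediate
16 | (2S,4S,6S)-2-(4-hydroxy-3-methoxyphenyl)-6-[2-(4-hydroxy-3-methoxyphenyl)ethyl]tetrahydro-2H-pyran-4-ol | COc1cc(CC[C@H]2C[C@H](O)C[C@@H](c3ccc(O)c(OC)c3)O2)ccc1O | target

## Step count and least certain steps

Total step count: 10 (steps 1–3 and 4–6 run in parallel). Longest linear sequence: 7 steps (1, 2, 3, 7, 8, 9, 10; the branch 4, 5, 6, 7, 8, 9, 10 is equally long).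

**Step 8 (key step).** The most likely failure is double-bond migration competing with ring closure. Ruthenium hydride species formed as the catalyst ages can shift the alkene of the 1-arylallyl ether into conjugation, after which that terminus no longer closes a six-membered ring; slow turnover at the α-branched vinyl group gives this process time. The fallback closes the ring through a carbon–oxygen and a carbon–carbon bond by Prins cyclisation and uses no metathesis. It sets out from 5 and comes back at 15. Alcohol 5 and commercial 4-benzyloxy-3-methoxybenzaldehyde would be condensed with CF3CO2H in CH2Cl2 at 0 °C. The oxocarbenium ion cyclises through a chair with both substituents equatorial and is captured equatorially to give (2S,4R,6S)-2-(4-benzyloxy-3-methoxyphenyl)-6-[2-(4-benzyloxy-3-methoxyphenyl)ethyl]tetrahydro-2H-pyran-4-yl trifluoroacetate F1. Aqueous K2CO3 in methanol would give the all-equatorial alcohol (2S,4R,6S)-2-(4-benzyloxy-3-methoxyphenyl)-6-[2-(4-benzyloxy-3-methoxyphenyl)ethyl]tetrahydro-2H-pyran-4-ol F2. Mitsunobu inversion (4-nitrobenzoic acid, PPh3, diisopropyl azodicarboxylate, THF) would give the axial ester (2S,4S,6S)-2-(4-benzyloxy-3-methoxyphenyl)-6-[2-(4-benzyloxy-3-methoxyphenyl)ethyl]tetrahydro-2H-pyran-4-yl 4-nitrobenzoate F3, and LiOH in THF–H2O would give 15. The known weakness of this fallback is oxonia-Cope exchange with an electron-rich aryl aldehyde, which low temperature and an excess of the acid should limit.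

**Step 7.** The most likely failure is loss of regio- or stereocontrol in the allylic substitution. The hindered secondary alkoxide may attack the unsubstituted allyl terminus, and the electron-rich branched ether can re-ionise on the catalyst, which erodes the configuration at C2 and drains material to the linear isomer. The fallback uses neither iridium nor metathesis and closes the ring by conjugate addition. It sets out from 5 and comes back at 15. Tsuji–Wacker oxidation of 5 (PdCl2 10 mol %, CuCl, O2, DMF–H2O) would give (S)-6-(4-benzyloxy-3-methoxyphenyl)-4-hydroxyhexan-2-one F4. Pyrrolidine-mediated aldol condensation at the methyl group with 4-benzyloxy-3-methoxybenzaldehyde would give (1E,5S)-1,7-bis(4-benzyloxy-3-methoxyphenyl)-5-hydroxyhept-1-en-3-one F5. Under the same amine, or on a sulfonic acid resin, F5 should close by reversible 6-endo oxa-Michael addition to the thermodynamically preferred cis ketone (2S,6S)-2-(4-benzyloxy-3-methoxyphenyl)-6-[2-(4-benzyloxy-3-methoxyphenyl)ethyl]tetrahydro-4H-pyran-4-one F6. LiBH(s-Bu)3 in THF at −78 °C attacks from the equatorial side and would give the axial alcohol 15. The weak point is β-elimination of F4 under the amine; a temporary silyl ether would remove it at the cost of two steps.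

**Step 9.** The most likely failures are incomplete regiocontrol of water attack (some C3 alcohol), electrophilic mercuration of the dialkoxyarenes, and reversion to the alkene by β-elimination during the borohydride reduction. The fallback replaces the organomercurial by a halohydrin whose carbon–halogen bond is cut homolytically, so the reduction cannot revert to the alkene. It sets out from 13 and comes back at 15. N-iodosuccinimide in MeCN–H2O at 0 °C would give, by the same diaxial opening, (2R,3R,4S,6S)-2-(4-benzyloxy-3-methoxyphenyl)-6-[2-(4-benzyloxy-3-methoxyphenyl)ethyl]-3-iodotetrahydro-2H-pyran-4-ol F7. Bu3SnH with azobisisobutyronitrile in toluene at 80 °C would then give 15.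

**Step 3.** The most likely failure is incomplete facial selectivity together with slow catalyst turnover on an unbranched aldehyde, which would pass a minor enantiomer of 5 into step 7 as a diastereomer of 12. The fallback replaces the catalytic Lewis acid and the stannane by a stoichiometric chiral allylborane that reacts through a closed Zimmerman–Traxler transition state. It sets out from 3 and comes back at 5. Brown allylboration with B-allyldiisopinocampheylborane derived from (−)-α-pinene (Et2O, −78 °C; then NaOH, H2O2) would give 5 directly; this pinene antipode is the one expected to give the S alcohol from an unbranched aldehyde.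

## Further compounds

F1 | step 8 | (2S,4R,6S)-2-(4-benzyloxy-3-methoxyphenyl)-6-[2-(4-benzyloxy-3-methoxyphenyl)ethyl]tetrahydro-2H-pyran-4-yl trifluoroacetate | COc1cc(CC[C@H]2C[C@@H](OC(=O)C(F)(F)F)C[C@@H](c3ccc(OCc4ccccc4)c(OC)c3)O2)ccc1OCc1ccccc1
F2 | step 8 | (2S,4R,6S)-2-(4-benzyloxy-3-methoxyphenyl)-6-[2-(4-benzyloxy-3-methoxyphenyl)ethyl]tetrahydro-2H-pyran-4-ol | COc1cc(CC[C@H]2C[C@@H](O)C[C@@H](c3ccc(OCc4ccccc4)c(OC)c3)O2)ccc1OCc1ccccc1
F3 | step 8 | (2S,4S,6S)-2-(4-benzyloxy-3-methoxyphenyl)-6-[2-(4-benzyloxy-3-methoxyphenyl)ethyl]tetrahydro-2H-pyran-4-yl 4-nitrobenzoate | COc1cc(CC[C@H]2C[C@H](OC(=O)c5ccc(cc5)[N+](=O)[O-])C[C@@H](c3ccc(OCc4ccccc4)c(OC)c3)O2)ccc1OCc1ccccc1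
F4 | step 7 | (S)-6-(4-benzyloxy-3-methoxyphenyl)-4-hydroxyhexan-2-one | COc1cc(CC[C@H](O)CC(C)=O)ccc1OCc1ccccc1
F5 | step 7 | (1E,5S)-1,7-bis(4-benzyloxy-3-methoxyphenyl)-5-hydroxyhept-1-en-3-one | COc1cc(CC[C@H](O)CC(=O)/C=C/c2ccc(OCc3ccccc3)c(OC)c2)ccc1OCc1ccccc1
F6 | step 7 | (2S,6S)-2-(4-benzyloxy-3-methoxyphenyl)-6-[2-(4-benzyloxy-3-methoxyphenyl)ethyl]tetrahydro-4H-pyran-4-one | COc1cc(CC[C@H]2CC(=O)C[C@@H](c3ccc(OCc4ccccc4)c(OC)c3)O2)ccc1OCc1ccccc1
F7 | step 9 | (2R,3R,4S,6S)-2-(4-benzyloxy-3-methoxyphenyl)-6-[2-(4-benzyloxy-3-methoxyphenyl)ethyl]-3-iodotetrahydro-2H-pyran-4-ol | COc1cc(CC[C@H]2C[C@H](O)[C@@H](I)[C@@H](c3ccc(OCc4ccccc4)c(OC)c3)O2)ccc1OCc1ccccc1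
F0 | step 3 | none | none
A1 | alternative 1 | (2S,6S)-2-(4-benzyloxy-3-methoxyphenyl)-6-[2-(4-benzyloxy-3-methoxyphenyl)ethyl]tetrahydro-4H-pyran-4-one | COc1cc(CC[C@H]2CC(=O)C[C@@H](c3ccc(OCc4ccccc4)c(OC)c3)O2)ccc1OCc1ccccc1
A2 | alternative 1 | (2S,6S)-2-(4-benzyloxy-3-methoxyphenyl)-6-[2-(4-benzyloxy-3-methoxyphenyl)ethyl]-4-methylidene-1,3-dioxane (2,6-cis) | COc1cc(CC[C@H]2CC(=C)O[C@@H](c3ccc(OCc4ccccc4)c(OC)c3)O2)ccc1OCc1ccccc1
A3 | alternative 1 | (2S,6S)-2-(4-benzyloxy-3-methoxyphenyl)-6-[2-(4-benzyloxy-3-methoxyphenyl)ethyl]-1,3-dioxan-4-one (2,6-cis) | COc1cc(CC[C@H]2CC(=O)O[C@@H](c3ccc(OCc4ccccc4)c(OC)c3)O2)ccc1OCc1ccccc1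
A4 | alternative 2 | 4-{2-[(2S,4S,6S)-4-hydroxy-6-(4-hydroxy-3-methoxyphenyl)tetrahydro-2H-pyran-2-yl]ethyl}-2-methoxyphenyl 2,2-dimethylpropanoate | COc1cc(CC[C@H]2C[C@H](O)C[C@@H](c3ccc(O)c(OC)c3)O2)ccc1OC(=O)C(C)(C)C
A5 | alternative 2 | (3R,5S)-1-(4-hydroxy-3-methoxyphenyl)-7-(3-methoxy-4-pivaloyloxyphenyl)heptane-3,5-diol (syn) | COc1cc(CC[C@H](O)C[C@H](O)CCc3ccc(O)c(OC)c3)ccc1OC(=O)C(C)(C)C
A6 | alternative 3 | ethyl 2-[(2R,4S,6S)-6-(4-benzyloxy-3-methoxyphenyl)-4-(tert-butyldimethylsilyloxy)tetrahydro-2H-pyran-2-yl]acetate | CCOC(=O)C[C@H]1C[C@H](O[Si](C)(C)C(C)(C)C)C[C@@H](c2ccc(OCc3ccccc3)c(OC)c2)O1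
A7 | alternative 3 | ethyl (E)-3-{[(1S,3R)-1-(4-benzyloxy-3-methoxyphenyl)-3-(tert-butyldimethylsilyloxy)-4-iodobutyl]oxy}prop-2-enoate | CCOC(=O)/C=C/O[C@H](c2ccc(OCc3ccccc3)c(OC)c2)C[C@H](CI)O[Si](C)(C)C(C)(C)C
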